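**Retrosynthetic overview**

1. The target is 19-[(2R)-2-methylbutanoyloxy]-ent-labd-8(17)-en-15-oic acid (labdane numbering for all carbons). The last bonds made are the C19 ester, the C15 acid (by oxidation) and C11–C12 (copper-catalysed alkyl–alkyl coupling of a C11 iodide with a chiral-pool C12–C15 Grignard reagent).
2. The bicyclic core, with C11 and C19 both as CO2Me, is cut at C1–C10 and at C8–C9. One tin hydride radical cascade of an acyclic iodo enyne diester closes ring A first (C1–C10, 6-exo-trig) and ring B second (C9–C8, 6-exo-dig) and leaves the 8(17)-methylidene.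
3. Enabling feature: C10 is the β-carbon of a (Z)-β-methyl enoate C10(CH3)=C9H–C11O2Me whose ester is cis to the C5 stereocentre. The iodide-bearing C1 ends the three-carbon chain on quaternary C4, and the other C5 arm, C6–C7–C8≡C17, ends in an alkyne. A(1,3) strain fixes the face of C10 that C1 attacks, and the alkyne traps the C9 radical.
4. The acyclic precursor comes from (R)-carvone (1). Two α′-alkylations build C4 next to C5; 1,4-hydrosilylation and ozonolysis open the carvone ring between C19 and C8; the C8 methyl ketone and then the C10 methyl ketone (from the isopropenyl group) become the alkyne and an ynoate; Me2CuLi brings C20 with the Z geometry.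
5. Ring order: ring A, then ring B, both in step 11. C4 and C5 come from carvone, C10 and C9 from the cascade, C13 and C2′ from the chiral pool.

Key step: step 11

Remark: compound 2 is carried on as its C6 epimer mixture (trans epimer drawn), because that centre is made planar again in step 2; the enantiopure diol 21 and acid 26 are taken as purchasable.

**Route**

Step 1
Reactants: 1 (R)-(−)-carvone
Product: 2 (5R,6S)-6-(3-chloropropyl)-2-methyl-5-(prop-1-en-2-yl)cyclohex-2-en-1-one
Conditions: LiN(iPr)2, THF, −78 °C; then ICH2CH2CH2Cl, DMPU, −78 °C to 0 °C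
Reagents that add atoms: 1-chloro-3-iodopropane, ClCCCI
Why: Kinetic α′-deprotonation gives the cross-conjugated lithium dienolate, which should be C-alkylated by the iodide end of the dihalide (enolate alkylation, SN2) mainly trans to the isopropenyl group, the chloride being kept as a latent radical precursor.

Step 2
Reactants: 2 (5R,6S)-6-(3-chloropropyl)-2-methyl-5-(prop-1-en-2-yl)cyclohex-2-en-1-one
Product: 3 (5S,6R)-6-(3-chloropropyl)-2,6-dimethyl-5-(prop-1-en-2-yl)cyclohex-2-en-1-one
Conditions: LiN(iPr)2, THF, −78 °C to −40 °C; then MeI, −78 °C to −20 °C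
Reagents that add atoms: iodomethane, CI
Why: Enolate alkylation in which MeI should enter axially on the face opposite the neighbouring pseudoaxial isopropenyl group (1,2-induction), so that methyl ends trans and the chloropropyl chain cis to isopropenyl, which is the C4/C5 relationship of the target.

Step 3
Reactants: 3 (5S,6R)-6-(3-chloropropyl)-2,6-dimethyl-5-(prop-1-en-2-yl)cyclohex-2-en-1-one
Product: 4 {[(5S,6R)-6-(3-chloropropyl)-2,6-dimethyl-5-(prop-1-en-2-yl)cyclohex-1-en-1-yl]oxy}triethylsilane
Conditions: Et3SiH, RhCl(PPh3)3 (2 mol %), PhH, 60 °C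
Reagents that add atoms: triethylsilane, CC[SiH](CC)CC
Why: Rhodium-catalysed 1,4-hydrosilylation of the enone (monohydrosilanes add in the conjugate sense) should give the regiodefined silyl enol ether without touching the 1,1-disubstituted alkene or the alkyl chloride; no stereocentre is formed.

Step 4
Reactants: 4 {[(5S,6R)-6-(3-chloropropyl)-2,6-dimethyl-5-(prop-1-en-2-yl)cyclohex-1-en-1-yl]oxy}triethylsilane
Product: 6 methyl (2R,3S)-2-(3-chloropropyl)-2-methyl-6-oxo-3-(prop-1-en-2-yl)heptanoate, via keto acid 5 (not isolated)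
Conditions: O3 (1.0 equiv), CH2Cl2/MeOH, −78 °C; Me2S; aqueous work-up; then TMSCHN2, PhMe/MeOH, 0 °C
Reagents that add atoms: ozone, [O-][O+]=O; (trimethylsilyl)diazomethane, C[Si](C)(C)C=[N+]=[N-]
Why: Ozonolysis of the silyl enol ether, the most electron-rich alkene present, should cleave the former ring bond to the C19 carboxylic acid and the C8 methyl ketone while one equivalent of ozone spares the isopropenyl group, and the crude acid is methylated with the diazoalkane.

Step 5
Reactants: 6 methyl (2R,3S)-2-(3-chloropropyl)-2-methyl-6-oxo-3-(prop-1-en-2-yl)heptanoate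
Product: 9 methyl (2R,3S)-2-(3-chloropropyl)-2-methyl-3-(prop-1-en-2-yl)-7-(trimethylsilyl)hept-6-ynoate, via enol phosphate 7 (not isolated), via lithium acetylide 8 (not isolated)
Conditions: LiN(iPr)2 (1.1 equiv), THF, −78 °C; ClP(O)(OEt)2, −78 °C to rt; LiN(iPr)2 (2.3 equiv), −78 °C to rt; TMSCl, −78 °C to rt
Reagents that add atoms: chlorotrimethylsilane, C[Si](C)(C)Cl; diethyl chlorophosphate, CCOP(=O)(Cl)OCC (its atoms stay in intermediate 7 only)
Why: Methyl ketone to alkyne conversion through the kinetic enol phosphate and amide-induced β-elimination, the lithium acetylide being capped in the flask as the C-silyl alkyne; the non-enolisable α-quaternary ester, the chloride and the alkene should be inert.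

Step 6
Reactants: 9 methyl (2R,3S)-2-(3-chloropropyl)-2-methyl-3-(prop-1-en-2-yl)-7-(trimethylsilyl)hept-6-ynoate
Product: 10 methyl (2R,3R)-3-acetyl-2-(3-chloropropyl)-2-methyl-7-(trimethylsilyl)hept-6-ynoate
Conditions: O3, CH2Cl2/MeOH, −78 °C; Me2S
Reagents that add atoms: ozone, [O-][O+]=O
Why: Ozonolysis with reductive work-up should turn the isopropenyl group into the C10 methyl ketone, a silyl alkyne reacting far more slowly with ozone than an alkene, and the α-stereocentre C5 is not enolised under these neutral conditions.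

Step 7
Reactants: 10 methyl (2R,3R)-3-acetyl-2-(3-chloropropyl)-2-methyl-7-(trimethylsilyl)hept-6-ynoate
Product: 13 dimethyl (4S,5R)-5-(3-chloropropyl)-5-methyl-4-[4-(trimethylsilyl)but-3-yn-1-yl]hex-2-ynedioate, via enol phosphate 11 (not isolated), via lithium acetylide 12 (not isolated)
Conditions: LiN(iPr)2 (1.1 equiv), THF, −78 °C; ClP(O)(OEt)2, −78 °C to rt; LiN(iPr)2 (2.3 equiv), −78 °C to 0 °C; ClCO2Me, −78 °C
Reagents that add atoms: methyl chloroformate, COC(=O)Cl; diethyl chlorophosphate, CCOP(=O)(Cl)OCC (its atoms stay in intermediate 11 only)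
Why: Second enol phosphate elimination (kinetic deprotonation at CH3 and not at the hindered tertiary C5–H) with acylation of the acetylide by the chloroformate should give the ynoate whose ester carbon is C11.

Step 8
Reactants: 13 dimethyl (4S,5R)-5-(3-chloropropyl)-5-methyl-4-[4-(trimethylsilyl)but-3-yn-1-yl]hex-2-ynedioate
Product: 14 dimethyl (2Z,4S,5R)-5-(3-chloropropyl)-3,5-dimethyl-4-[4-(trimethylsilyl)but-3-yn-1-yl]hex-2-enedioate
Conditions: Me2CuLi (from MeLi and CuI, 1.3 equiv), THF, −78 °C; MeOH quench at −78 °C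
Reagents that add atoms: lithium dimethylcuprate, [Li+].C[Cu-]C (made from methyllithium, [Li]C, and CuI)
Why: Organocuprate conjugate addition to an alkynoate is a stereospecific syn carbocupration, so cold protonation should leave the new methyl (C20) cis to H-9 and the ester cis to C5 (the Z enoate).

Step 9
Reactants: 14 dimethyl (2Z,4S,5R)-5-(3-chloropropyl)-3,5-dimethyl-4-[4-(trimethylsilyl)but-3-yn-1-yl]hex-2-enedioate
Product: 15 dimethyl (2Z,4S,5R)-4-(but-3-yn-1-yl)-5-(3-chloropropyl)-3,5-dimethylhex-2-enedioate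
Conditions: K2CO3 (0.3 equiv), MeOH, rt
Reagents that add atoms: none
Why: Carbonate-catalysed methanolysis of the alkynyl C–Si bond (protodesilylation) should free the terminal alkyne, while the esters, the chloride and the hindered β,β-disubstituted enoate are stable at room temperature.

Step 10
Reactants: 15 dimethyl (2Z,4S,5R)-4-(but-3-yn-1-yl)-5-(3-chloropropyl)-3,5-dimethylhex-2-enedioate
Product: 16 dimethyl (2Z,4S,5R)-4-(but-3-yn-1-yl)-5-(3-iodopropyl)-3,5-dimethylhex-2-enedioate
Conditions: NaI (5 equiv), 2-butanone, 80 °C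
Reagents that add atoms: sodium iodide, [Na+].[I-]
Why: Finkelstein halide exchange (SN2) at the unhindered primary chloride, driven by precipitation of NaCl, should install the iodide needed for fast halogen abstraction.

Step 11
Reactants: 16 dimethyl (2Z,4S,5R)-4-(but-3-yn-1-yl)-5-(3-iodopropyl)-3,5-dimethylhex-2-enedioate
Product: 18 dimethyl (1R,4aS,5R,8aR)-5,8a-dimethyl-2-methylidenedecahydronaphthalene-1,5-dicarboxylate, via C9 radical 17 (not isolated)
Conditions: Bu3SnH (1.3 equiv) and AIBN (0.2 equiv) added over 8 h by syringe pump, PhH (5 mM), 80 °C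
Reagents that add atoms: none
Why: Bu3Sn• abstracts iodine from C1, the primary radical adds 6-exo-trig to C10 (the enoate β-carbon; ring A, the C1–C10 bond and the quaternary centre), the C9 α-ester radical 17 adds 6-exo-dig to C8 of the alkyne (ring B), and the C17 vinyl radical takes H from Bu3SnH, which leaves the 8(17)-methylidene. The closest known reaction type is the tin hydride-mediated tandem radical cyclisation of an ω-iodo enoate that ends on an alkyne (Giese-type conjugate addition followed by exo-dig closure). C10 is controlled by A(1,3) strain: the ester on C9 is cis to C5, so H-5 must lie in the enoate plane, C4 and C6 sit on opposite faces, and C1 can reach C10 only on the face of C4 through a chair with the C6 arm equatorial and CH3-20 axial, that is H-5 and CH3-20 anti (trans-decalin). C9 is set in the second, chair-like closure, in which the planar ester-bearing radical keeps CO2Me eclipsed with the small CH3-20 and away from C5, so that CO2Me (C11) should end equatorial. The step needs each cyclisation to beat hydrogen transfer from the stannane and 1,5-hydrogen shift, and exo to beat endo attack: slow addition keeps Bu3SnH near millimolar, the in-plane H-5 is not activated for abstraction, and the polarised enoate (large LUMO coefficient at C10) and the short alkyne tether direct both additions.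

Step 12
Reactants: 18 dimethyl (1R,4aS,5R,8aR)-5,8a-dimethyl-2-methylidenedecahydronaphthalene-1,5-dicarboxylate
Product: 19 12,13,14,15,16-pentanor-ent-labd-8(17)-ene-11,19-diol
Conditions: LiAlH4 (4 equiv), THF, 0 °C to reflux; aqueous NaOH work-up
Reagents that add atoms: none
Why: Hydride reduction of both methyl esters (the hindered axial C19 ester needs reflux) should give the diol without touching the isolated alkene or any stereocentre.

Step 13
Reactants: 19 12,13,14,15,16-pentanor-ent-labd-8(17)-ene-11,19-diol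
Product: 20 11-iodo-12,13,14,15,16-pentanor-ent-labd-8(17)-en-19-ol
Conditions: PPh3 (1.2 equiv), imidazole, I2 (1.2 equiv), CH2Cl2, 0 °C to rt
Reagents that add atoms: iodine, II
Why: Appel-type iodination in which SN2 displacement of the alkoxyphosphonium should occur only at the β-branched C11 carbinol, because the neopentyl, 1,3-diaxially shielded C19 carbinol cannot undergo backside attack and is returned on work-up.

Step 14
Reactants: 21 (S)-2-methylbutane-1,4-diol
Product: 22 (S)-4-[(tert-butyldiphenylsilyl)oxy]-2-methylbutan-1-ol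
Conditions: TBDPSCl (1.0 equiv), imidazole, CH2Cl2, −20 °C
Reagents that add atoms: tert-butyl(chloro)diphenylsilane, CC(C)(C)[Si](Cl)(c1ccccc1)c1ccccc1
Why: Silylation with a bulky chlorosilane at low temperature should favour the hydroxyl remote from the methyl branch (the regioisomer is removed by chromatography), and the stereocentre comes unchanged from the chiral pool.

Step 15
Reactants: 22 (S)-4-[(tert-butyldiphenylsilyl)oxy]-2-methylbutan-1-ol
Product: 23 (S)-(4-bromo-3-methylbutoxy)(tert-butyl)diphenylsilane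
Conditions: CBr4, PPh3, CH2Cl2, 0 °C
Reagents that add atoms: tetrabromomethane, BrC(Br)(Br)Br
Why: Appel bromination (SN2 at the primary carbon next to, not at, the stereocentre) should give the bromide without racemisation.

Step 16
Reactants: 20 11-iodo-12,13,14,15,16-pentanor-ent-labd-8(17)-en-19-ol; 23 (S)-(4-bromo-3-methylbutoxy)(tert-butyl)diphenylsilane
Product: 25 (13R)-15-[(tert-butyldiphenylsilyl)oxy]-ent-labd-8(17)-en-19-ol, via Grignard reagent 24 (not isolated)
Conditions: 23 (3.3 equiv), Mg, THF, 40 °C; then 20, Li2CuCl4 (5 mol %), THF, −30 °C to 0 °C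
Reagents that add atoms: magnesium, [Mg] (its atom stays in intermediate 24 only)
Why: Copper-catalysed alkyl–alkyl cross-coupling of a primary iodide with a primary Grignard reagent should form C11–C12, the first equivalent of 24 only deprotonating the C19 hydroxyl, and the C13 centre arrives intact from 23.

Step 17
Reactants: 25 (13R)-15-[(tert-butyldiphenylsilyl)oxy]-ent-labd-8(17)-en-19-ol; 26 (R)-2-methylbutanoic acid
Product: 27 (13R)-15-[(tert-butyldiphenylsilyl)oxy]-ent-labd-8(17)-en-19-yl (2R)-2-methylbutanoate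
Conditions: DCC (1.6 equiv), DMAP (0.2 equiv), CH2Cl2, 0 °C to rt
Reagents that add atoms: none
Why: Steglich esterification should acylate the only free hydroxyl, the neopentyl C19–OH, and the α-stereocentre of the acid is retained because DMAP loading and temperature are kept low.

Step 18
Reactants: 27 (13R)-15-[(tert-butyldiphenylsilyl)oxy]-ent-labd-8(17)-en-19-yl (2R)-2-methylbutanoate
Product: 28 (13R)-15-hydroxy-ent-labd-8(17)-en-19-yl (2R)-2-methylbutanoate
Conditions: Bu4NF (1.5 equiv), AcOH (1.5 equiv), THF, rt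
Reagents that add atoms: none
Why: Fluoride-mediated cleavage of the primary silyl ether, buffered with acetic acid so that the hindered C19 ester should not be attacked by basic fluoride.

Step 19
Reactants: 28 (13R)-15-hydroxy-ent-labd-8(17)-en-19-yl (2R)-2-methylbutanoate
Product: 29 (3R)-5-[(1R,4aS,5R,8aS)-5,8a-dimethyl-5-({[(2R)-2-methylbutanoyl]oxy}methyl)-2-methylidenedecahydronaphthalen-1-yl]-3-methylpentanoic acid
Conditions: TEMPO (0.2 equiv), PhI(OAc)2 (2.5 equiv), MeCN/H2O 1:1, rt
Reagents that add atoms: water, O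
Why: Oxoammonium (TEMPO) oxidation in aqueous acetonitrile should take the primary alcohol through the aldehyde hydrate to the carboxylic acid without affecting the ester, the 1,1-disubstituted alkene or any stereocentre.

**Compound list**

1 | (R)-(−)-carvone, (5R)-2-methyl-5-(prop-1-en-2-yl)cyclohex-2-en-1-one | CC1=CC[C@H](CC1=O)C(C)=C | starting material
2 | (5R,6S)-6-(3-chloropropyl)-2-methyl-5-(prop-1-en-2-yl)cyclohex-2-en-1-one (trans epimer drawn) | O=C1C(C)=CC[C@@H](C(C)=C)[C@@H]1CCCCl | intermediate
3 | (5S,6R)-6-(3-chloropropyl)-2,6-dimethyl-5-(prop-1-en-2-yl)cyclohex-2-en-1-one (6-methyl trans to isopropenyl) | O=C1C(C)=CC[C@@H](C(C)=C)[C@@]1(C)CCCCl | intermediate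
4 | {[(5S,6R)-6-(3-chloropropyl)-2,6-dimethyl-5-(prop-1-en-2-yl)cyclohex-1-en-1-yl]oxy}triethylsilane | CC[Si](CC)(CC)OC1=C(C)CC[C@@H](C(C)=C)[C@@]1(C)CCCCl | intermediate
5 | (2R,3S)-2-(3-chloropropyl)-2-methyl-6-oxo-3-(prop-1-en-2-yl)heptanoic acid | OC(=O)[C@](C)(CCCCl)[C@@H](CCC(C)=O)C(C)=C | intermediate
6 | methyl (2R,3S)-2-(3-chloropropyl)-2-methyl-6-oxo-3-(prop-1-en-2-yl)heptanoate | COC(=O)[C@](C)(CCCCl)[C@@H](CCC(C)=O)C(C)=C | intermediate
7 | methyl (2R,3S)-2-(3-chloropropyl)-6-[(diethoxyphosphoryl)oxy]-2-methyl-3-(prop-1-en-2-yl)hept-6-enoate (enol phosphate) | COC(=O)[C@](C)(CCCCl)[C@@H](CCC(=C)OP(=O)(OCC)OCC)C(C)=C | intermediate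
8 | lithium acetylide of methyl (2R,3S)-2-(3-chloropropyl)-2-methyl-3-(prop-1-en-2-yl)hept-6-ynoate | COC(=O)[C@](C)(CCCCl)[C@@H](CCC#C[Li])C(C)=C | intermediate
9 | methyl (2R,3S)-2-(3-chloropropyl)-2-methyl-3-(prop-1-en-2-yl)-7-(trimethylsilyl)hept-6-ynoate | COC(=O)[C@](C)(CCCCl)[C@@H](CCC#C[Si](C)(C)C)C(C)=C | intermediate
10 | methyl (2R,3R)-3-acetyl-2-(3-chloropropyl)-2-methyl-7-(trimethylsilyl)hept-6-ynoate | COC(=O)[C@](C)(CCCCl)[C@@H](CCC#C[Si](C)(C)C)C(C)=O | intermediate
11 | methyl (2R,3R)-2-(3-chloropropyl)-3-{1-[(diethoxyphosphoryl)oxy]ethenyl}-2-methyl-7-(trimethylsilyl)hept-6-ynoate (enol phosphate) | COC(=O)[C@](C)(CCCCl)[C@@H](CCC#C[Si](C)(C)C)C(=C)OP(=O)(OCC)OCC | intermediate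
12 | methyl (2R,3S)-2-(3-chloropropyl)-3-(lithioethynyl)-2-methyl-7-(trimethylsilyl)hept-6-ynoate (lithium acetylide) | COC(=O)[C@](C)(CCCCl)[C@@H](CCC#C[Si](C)(C)C)C#C[Li] | intermediate
13 | dimethyl (4S,5R)-5-(3-chloropropyl)-5-methyl-4-[4-(trimethylsilyl)but-3-yn-1-yl]hex-2-ynedioate | COC(=O)[C@](C)(CCCCl)[C@@H](CCC#C[Si](C)(C)C)C#CC(=O)OC | intermediate
14 | dimethyl (2Z,4S,5R)-5-(3-chloropropyl)-3,5-dimethyl-4-[4-(trimethylsilyl)but-3-yn-1-yl]hex-2-enedioate | COC(=O)[C@](C)(CCCCl)[C@@H](CCC#C[Si](C)(C)C)/C(C)=C\C(=O)OC | intermediate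
15 | dimethyl (2Z,4S,5R)-4-(but-3-yn-1-yl)-5-(3-chloropropyl)-3,5-dimethylhex-2-enedioate | COC(=O)[C@](C)(CCCCl)[C@@H](CCC#C)/C(C)=C\C(=O)OC | intermediate
16 | dimethyl (2Z,4S,5R)-4-(but-3-yn-1-yl)-5-(3-iodopropyl)-3,5-dimethylhex-2-enedioate | COC(=O)[C@](C)(CCCI)[C@@H](CCC#C)/C(C)=C\C(=O)OC | intermediate
17 | C9 α-ester radical with ring A closed (C1–C10 bond formed, alkyne arm still open) | C#CCC[C@@H]1[C@](C)(C(=O)OC)CCC[C@@]1(C)[CH]C(=O)OC | intermediate
18 | dimethyl (1R,4aS,5R,8aR)-5,8a-dimethyl-2-methylidenedecahydronaphthalene-1,5-dicarboxylate (dimethyl 12,13,14,15,16-pentanor-ent-labd-8(17)-ene-11,19-dioate; trans-decalin, C19 ester axial and cis to CH3-20, C11 ester equatorial) | C=C1CC[C@@H]2[C@](C)(C(=O)OC)CCC[C@@]2(C)[C@@H]1C(=O)OC | intermediate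
19 | 12,13,14,15,16-pentanor-ent-labd-8(17)-ene-11,19-diol | C=C1CC[C@@H]2[C@](C)(CO)CCC[C@@]2(C)[C@@H]1CO | intermediate
20 | 11-iodo-12,13,14,15,16-pentanor-ent-labd-8(17)-en-19-ol | C=C1CC[C@@H]2[C@](C)(CO)CCC[C@@]2(C)[C@@H]1CI | intermediate
21 | (S)-2-methylbutane-1,4-diol | OC[C@@H](C)CCO | starting material
22 | (S)-4-[(tert-butyldiphenylsilyl)oxy]-2-methylbutan-1-ol | OC[C@@H](C)CCO[Si](c1ccccc1)(c1ccccc1)C(C)(C)C | intermediate
23 | (S)-(4-bromo-3-methylbutoxy)(tert-butyl)diphenylsilane | BrC[C@@H](C)CCO[Si](c1ccccc1)(c1ccccc1)C(C)(C)C | intermediate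
24 | {(2S)-4-[(tert-butyldiphenylsilyl)oxy]-2-methylbutyl}magnesium bromide | Br[Mg]C[C@@H](C)CCO[Si](c1ccccc1)(c1ccccc1)C(C)(C)C | intermediate
25 | (13R)-15-[(tert-butyldiphenylsilyl)oxy]-ent-labd-8(17)-en-19-ol | C=C1CC[C@@H]2[C@](C)(CO)CCC[C@@]2(C)[C@@H]1CC[C@@H](C)CCO[Si](c1ccccc1)(c1ccccc1)C(C)(C)C | intermediate
26 | (R)-2-methylbutanoic acid | CC[C@@H](C)C(=O)O | starting material
27 | (13R)-15-[(tert-butyldiphenylsilyl)oxy]-ent-labd-8(17)-en-19-yl (2R)-2-methylbutanoate | C=C1CC[C@@H]2[C@](C)(COC(=O)[C@H](C)CC)CCC[C@@]2(C)[C@@H]1CC[C@@H](C)CCO[Si](c1ccccc1)(c1ccccc1)C(C)(C)C | intermediate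
28 | (13R)-15-hydroxy-ent-labd-8(17)-en-19-yl (2R)-2-methylbutanoate | C=C1CC[C@@H]2[C@](C)(COC(=O)[C@H](C)CC)CCC[C@@]2(C)[C@@H]1CC[C@@H](C)CCO | intermediate
29 | (3R)-5-[(1R,4aS,5R,8aS)-5,8a-dimethyl-5-({[(2R)-2-methylbutanoyl]oxy}methyl)-2-methylidenedecahydronaphthalen-1-yl]-3-methylpentanoic acid | C=C1CC[C@@H]2[C@](C)(COC(=O)[C@H](C)CC)CCC[C@@]2(C)[C@@H]1CC[C@@H](C)CC(=O)O | target

**Step count and risks**

Total step count: 19. Longest linear sequence: 17 steps (steps 1 to 13 and 16 to 19, from 1 to 29).

Steps most likely to fail: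

Step 11. The C9 α-ester radical may capture hydrogen from the stannane before it closes onto the alkyne, so that only ring A forms. The fallback sets out from 16 and comes back at 18. The same radical closure is run deliberately with Bu3SnH in one portion (0.05 M, AIBN, PhH, 80 °C) to give the monocyclic diester methyl (1R,2S,3S)-2-(but-3-yn-1-yl)-3-(2-methoxy-2-oxoethyl)-1,3-dimethylcyclohexane-1-carboxylate F1. Its only enolisable ester is silylated (LiN(SiMe3)2, TBSCl, THF/DMPU, −78 °C, cold neutral quench) to the tert-butyldimethylsilyl ketene acetal of the C11 ester F2. A cationic monovalent gold catalyst (Ph3PAuCl/AgOTf, CH2Cl2/MeOH, rt) then effects the polar 6-exo-dig carbocyclisation (Conia-ene type) onto the terminal alkyne, which should give 18.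

Step 16. Substitution at the β-branched, neopentyl-like C11 may be so slow that elimination or halogen–metal exchange takes over. The fallback sets out from 20 and 23 and comes back at 25. Zinc insertion into 23 (Zn dust, LiCl, THF, 40 °C) gives {(2S)-4-[(tert-butyldiphenylsilyl)oxy]-2-methylbutyl}zinc bromide F3. F3 is joined to iodide 20 by nickel-catalysed alkyl–alkyl Negishi coupling (Ni(cod)2, zerovalent nickel, with s-Bu-Pybox, DMA, rt; 2.5 equiv of F3, one equivalent being quenched by the hydroxyl). In this coupling the C–I bond is broken by halogen abstraction and not by backside attack.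

Step 4. Ozone may also attack the isopropenyl group (over-oxidation), or cleavage may stay incomplete if ozone is under-dosed. The fallback sets out from 4 and comes back at 6 without ozone. Rubottom oxidation (mCPBA, NaHCO3, CH2Cl2, −20 °C; then 1 M HCl, THF) gives (5S,6R)-6-(3-chloropropyl)-2-hydroxy-2,6-dimethyl-5-(prop-1-en-2-yl)cyclohexan-1-one F4. Pb(OAc)4 in MeOH/PhH at 0 °C then cleaves the bond between the carbonyl and the carbinol carbon, which should give the methyl ester and the methyl ketone of 6 in one operation.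

Further compounds
F1 | step 11 | methyl (1R,2S,3S)-2-(but-3-yn-1-yl)-3-(2-methoxy-2-oxoethyl)-1,3-dimethylcyclohexane-1-carboxylate | C#CCC[C@@H]1[C@](C)(C(=O)OC)CCC[C@@]1(C)CC(=O)OC
F2 | step 11 | tert-butyldimethylsilyl ketene acetal of the C11 ester of F1 (ketene acetal geometry not defined) | C#CCC[C@@H]1[C@](C)(C(=O)OC)CCC[C@@]1(C)C=C(OC)O[Si](C)(C)C(C)(C)C
F3 | step 16 | {(2S)-4-[(tert-butyldiphenylsilyl)oxy]-2-methylbutyl}zinc bromide | Br[Zn]C[C@@H](C)CCO[Si](c1ccccc1)(c1ccccc1)C(C)(C)C
F4 | step 4 | (5S,6R)-6-(3-chloropropyl)-2-hydroxy-2,6-dimethyl-5-(prop-1-en-2-yl)cyclohexan-1-one (both C2 epimers) | O=C1C(C)(O)CC[C@@H](C(C)=C)[C@@]1(C)CCCCl
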